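**Assumption:** the SMILES is read literally, i.e. a cis-fused decalin (2S,4aR,8aS in naphthalene numbering; H-4a, CH3-8a and CH3-2 on one face) with an E exocyclic alkene; nerylacetone is bought in its ≥95% Z grade.

**Retrosynthetic overview**
1. The last bond made is the arene C5–O bond: C–H to C–O hydroxylation (Elbs persulfate oxidation) of the 2,4-dihydroxy-3-alkenylbenzaldehyde, so the arene enters as cheap 2,4-dihydroxybenzaldehyde.
2. The styrene C=C comes from a benzylic alcohol (acid: dehydration plus MOM loss), made from the decalin carbaldehyde and C3-lithiated 2,4-bis(methoxymethoxy)benzaldehyde (aldehyde masked in the flask).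
3. The carbaldehyde comes from the saturated ester; its C-methyl centre is set by dissolving-metal reduction of the tetrasubstituted enoate, which comes via the enol triflate from a cis-fused bicyclic β-keto ester.
4. The β-keto ester comes from the acyclic (Z)-dienyl β-keto ester (from nerylacetone): rings A and B close in one proton-initiated cascade (ring A first, then ring B); the benzene ring is bought.

**Route**

Step 1
Reactants: 1 nerylacetone, (5Z)-6,10-dimethylundeca-5,9-dien-2-one
Product: 2 methyl (6Z)-7,11-dimethyl-3-oxododeca-6,10-dienoate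
Conditions: NaH (2.2 equiv), (MeO)2CO, THF, reflux; AcOH quench
Reagents that add atoms: dimethyl carbonate COC(=O)OC
Why: crossed Claisen condensation in which the methyl-side ketone enolate is C-acylated and the equilibrium is pulled over by the stabilised β-keto ester enolate, while the Z alkene is untouched.

Step 2
Reactants: 2 methyl (6Z)-7,11-dimethyl-3-oxododeca-6,10-dienoate
Product: 3 methyl (1S,4aR,8aS)-5,5,8a-trimethyl-2-oxodecahydronaphthalene-1-carboxylate (cis-fused)
Conditions: chiral IDPi Brønsted acid (5 mol %; NH-bridged bis(3,3'-diaryl-BINOL-phosphoryl) imide with N-triflyl groups, aryl = 3,5-(CF3)2C6H3; antipode chosen by screening), (CF3)3COH/CH2Cl2, −40 °C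
Reagents that add atoms: none
Why: Proposed new method: the confined chiral acid protonates the terminal trisubstituted alkene on one enantioface while its anion holds the hydrogen-bonded β-keto ester enol over the chair–chair folded diene, so that antiperiplanar addition across the Z alkene closes ring A and then ring B with H-4a and CH3-8a on the same face (cis fusion, 4aR,8aS), C-attack of the enol being irreversible whereas O-attack reverts, and C1 settles as the equatorial ester; the closest known reactions are IDPi-catalysed proton-initiated cyclizations of E-polyenes terminated by a hydroxyl group and the racemic SnCl4-promoted cyclization of olefinic β-keto esters.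

Step 3
Reactants: 3 methyl (1S,4aR,8aS)-5,5,8a-trimethyl-2-oxodecahydronaphthalene-1-carboxylate
Product: 4 methyl (4aR,8aS)-5,5,8a-trimethyl-2-{[(trifluoromethyl)sulfonyl]oxy}-3,4,4a,5,6,7,8,8a-octahydronaphthalene-1-carboxylate
Conditions: NaH, THF, 0 °C; PhNTf2, 0 °C to rt; 1 M HCl work-up
Reagents that add atoms: N-phenylbis(trifluoromethanesulfonimide) O=S(=O)(N(c1ccccc1)S(=O)(=O)C(F)(F)F)C(F)(F)F
Why: O-sulfonylation of the β-keto ester enolate gives the tetrasubstituted enol triflate, which marks the ketone carbon for methylation and erases the inconsequential C1 centre.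

Step 4
Reactants: 4 the enol triflate
Product: 5 methyl (4aR,8aS)-2,5,5,8a-tetramethyl-3,4,4a,5,6,7,8,8a-octahydronaphthalene-1-carboxylate
Conditions: MeMgBr (1.5 equiv), Fe(acac)3 (5 mol %), THF/NMP, −30 °C
Reagents that add atoms: methylmagnesium bromide C[Mg]Br
Why: iron-catalysed Kochi-type cross-coupling of an alkenyl triflate with a Grignard reagent, which at −30 °C is much faster than attack on the hindered conjugated ester.

Step 5
Reactants: 5 the tetrasubstituted enoate
Product: 6 methyl (1R,2S,4aR,8aS)-2,5,5,8a-tetramethyldecahydronaphthalene-1-carboxylate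
Conditions: Li, NH3(l)/THF, t-BuOH (1 equiv), −78 °C; NH4Cl; then cat. NaOMe, MeOH, 50 °C
Reagents that add atoms: none
Why: dissolving-metal (Birch-type) conjugate reduction in which the β-carbon is protonated axially on the more stable cis-decalin half-chair (the one keeping the gem-dimethyl carbon equatorial on ring B), which leaves the C2 methyl equatorial and cis to the angular methyl (2S), after which methoxide equilibrates C1 to the equatorial ester (1R).

Step 6
Reactants: 6 the saturated ester
Product: 7 (1R,2S,4aR,8aS)-2,5,5,8a-tetramethyldecahydronaphthalene-1-carbaldehyde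
Conditions: i-Bu2AlH (1.2 equiv), CH2Cl2, −78 °C; aqueous potassium sodium tartrate (KNaC4H4O6)
Reagents that add atoms: none
Why: partial hydride reduction of a hindered methyl ester at −78 °C stops at the aldehyde oxidation level until work-up, and the epimerisable C1 centre is immaterial because it becomes sp2 later.

Step 7
Reactants: 8 2,4-dihydroxybenzaldehyde
Product: 9 2,4-bis(methoxymethoxy)benzaldehyde
Conditions: NaH (2.4 equiv), MOMCl (2.4 equiv), DMF, 0 °C to rt
Reagents that add atoms: chloromethyl methyl ether COCCl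
Why: Williamson-type O-alkylation of both phenoxides, including the hydrogen-bonded one, which installs the two ortho-directing groups that flank C3.

Step 8
Reactants: 9 2,4-bis(methoxymethoxy)benzaldehyde (1.6 equiv); 7 the decalin carbaldehyde
Product: 13 3-{hydroxy[(1R,2S,4aR,8aS)-2,5,5,8a-tetramethyldecahydronaphthalen-1-yl]methyl}-2,4-bis(methoxymethoxy)benzaldehyde (carbinol epimers), via lithium amino alkoxide 10 (not isolated), via 3-lithio arene 11 (not isolated), via dilithium adduct 12 (not isolated)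
Conditions: N-methylpiperazine, n-BuLi, THF, −20 °C; 9; n-BuLi (1.5 equiv), −20 to 0 °C; 7, −78 to 0 °C; aq NH4Cl
Reagents that add atoms: none
Why: the aryl aldehyde is masked in the flask as a weakly directing α-amino alkoxide, directed ortho-lithiation then occurs at the carbon between the two MOM ethers, and 1,2-addition to the aliphatic aldehyde gives a carbinol whose epimer ratio does not matter because that carbon becomes sp2 in the next step.

Step 9
Reactants: 13 the benzylic alcohol
Product: 14 2,4-dihydroxy-3-{(E)-[(2S,4aR,8aS)-2,5,5,8a-tetramethyloctahydronaphthalen-1(2H)-ylidene]methyl}benzaldehyde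
Conditions: 2 M HCl, MeOH/THF, 0 °C to rt, short reaction time
Reagents that add atoms: none
Why: acid methanolysis removes both MOM acetals and ionises the doubly ortho-oxygenated benzylic alcohol, and E1 loss of the only β-hydrogen gives the styrene with the aryl group turned toward the tertiary C2 and away from the quaternary C8a (E), leaving the C2 centre untouched.

Step 10
Reactants: 14 the 2,4-dihydroxy-3-alkenylbenzaldehyde
Product: 16 2,4,5-trihydroxy-3-{(E)-[(2S,4aR,8aS)-2,5,5,8a-tetramethyloctahydronaphthalen-1(2H)-ylidene]methyl}benzaldehyde (target), via aryl potassium sulfate 15 (not isolated)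
Conditions: K2S2O8 (1.1 equiv), aq KOH/pyridine, 0 °C to rt; then dilute HCl to pH 2, THF/EtOAc, 40 °C
Reagents that add atoms: potassium peroxodisulfate [K+].[K+].[O-]S(=O)(=O)OOS(=O)(=O)[O-]
Why: Elbs persulfate oxidation, in which the phenoxide attacks the peroxide oxygen through C5 (para to the 2-oxide, ortho to the 4-oxide, the only free activated position) to give an aryl sulfate that resists over-oxidation and is solvolysed under mild acid, while the hindered alkene and the aldehyde are not touched by this nucleophilic arene oxidation.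

**Compound list**
1 | nerylacetone, (5Z)-6,10-dimethylundeca-5,9-dien-2-one | CC(=O)CC/C=C(/C)CCC=C(C)C | starting material
2 | methyl (6Z)-7,11-dimethyl-3-oxododeca-6,10-dienoate | COC(=O)CC(=O)CC/C=C(/C)CCC=C(C)C | intermediate
3 | methyl (1S,4aR,8aS)-5,5,8a-trimethyl-2-oxodecahydronaphthalene-1-carboxylate (cis-fused) | O=C1CC[C@@H]2C(C)(C)CCC[C@]2(C)[C@@H]1C(=O)OC | intermediate
4 | methyl (4aR,8aS)-5,5,8a-trimethyl-2-{[(trifluoromethyl)sulfonyl]oxy}-3,4,4a,5,6,7,8,8a-octahydronaphthalene-1-carboxylate | FC(F)(F)S(=O)(=O)OC=1CC[C@@H]2C(C)(C)CCC[C@]2(C)C=1C(=O)OC | intermediate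
5 | methyl (4aR,8aS)-2,5,5,8a-tetramethyl-3,4,4a,5,6,7,8,8a-octahydronaphthalene-1-carboxylate | CC=1CC[C@@H]2C(C)(C)CCC[C@]2(C)C=1C(=O)OC | intermediate
6 | methyl (1R,2S,4aR,8aS)-2,5,5,8a-tetramethyldecahydronaphthalene-1-carboxylate | C[C@H]1CC[C@@H]2C(C)(C)CCC[C@]2(C)[C@@H]1C(=O)OC | intermediate
7 | (1R,2S,4aR,8aS)-2,5,5,8a-tetramethyldecahydronaphthalene-1-carbaldehyde | C[C@H]1CC[C@@H]2C(C)(C)CCC[C@]2(C)[C@@H]1C=O | intermediate
8 | 2,4-dihydroxybenzaldehyde | O=Cc1ccc(O)cc1O | starting material
9 | 2,4-bis(methoxymethoxy)benzaldehyde | COCOc1ccc(C=O)c(OCOC)c1 | intermediate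
10 | lithium α-amino alkoxide from 9 and lithium 4-methylpiperazin-1-ide | COCOc1ccc(C(O[Li])N2CCN(C)CC2)c(OCOC)c1 | intermediate
11 | 3-lithio derivative of 10 (lithium between the two MOM ethers) | COCOc1ccc(C(O[Li])N2CCN(C)CC2)c(OCOC)c1[Li] | intermediate
12 | dilithium adduct of 11 and 7 (benzylic alkoxide, aldehyde still masked) | C[C@H]1CC[C@@H]2C(C)(C)CCC[C@]2(C)[C@@H]1C(O[Li])c1c(OCOC)ccc(C(O[Li])N2CCN(C)CC2)c1OCOC | intermediate
13 | 3-{hydroxy[(1R,2S,4aR,8aS)-2,5,5,8a-tetramethyldecahydronaphthalen-1-yl]methyl}-2,4-bis(methoxymethoxy)benzaldehyde (carbinol epimers) | C[C@H]1CC[C@@H]2C(C)(C)CCC[C@]2(C)[C@@H]1C(O)c1c(OCOC)ccc(C=O)c1OCOC | intermediate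
14 | 2,4-dihydroxy-3-{(E)-[(2S,4aR,8aS)-2,5,5,8a-tetramethyloctahydronaphthalen-1(2H)-ylidene]methyl}benzaldehyde | C[C@H]1CC[C@@H]2C(C)(C)CCC[C@]2(C)/C1=C/c1c(O)ccc(C=O)c1O | intermediate
15 | potassium 5-formyl-2,4-dihydroxy-3-{(E)-[(2S,4aR,8aS)-2,5,5,8a-tetramethyloctahydronaphthalen-1(2H)-ylidene]methyl}phenyl sulfate | C[C@H]1CC[C@@H]2C(C)(C)CCC[C@]2(C)/C1=C/c1c(O)c(OS(=O)(=O)[O-])cc(C=O)c1O.[K+] | intermediate
16 | 2,4,5-trihydroxy-3-{(E)-[(2S,4aR,8aS)-2,5,5,8a-tetramethyloctahydronaphthalen-1(2H)-ylidene]methyl}benzaldehyde | C[C@H]1CC[C@@H]2C(C)(C)CCC[C@]2(C)/C1=C/c1c(O)c(O)cc(C=O)c1O | target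

**Step count and risks**

Total step count: 10. Longest linear sequence: 9 (steps 1 to 6, then 8, 9, 10).

The three steps most likely to fail:

Step 2 (the proposed new enantioselective bicyclization; risks are low enantioselectivity, O-cyclization or monocyclization). Fallback with known chemistry, setting out from 2 and coming back at 3: 2 is cyclised with SnCl4 in CH2Cl2 at 0 °C (the known Z-to-cis cyclization of olefinic β-keto esters) to the racemate, i.e. 3 together with its mirror image methyl (1R,4aS,8aR)-5,5,8a-trimethyl-2-oxodecahydronaphthalene-1-carboxylate F1. The mixture is transesterified with (1R,2S,5R)-menthol (cat. DMAP, toluene, reflux, through the acyl ketene) to the diastereomers (1R,2S,5R)-menthyl (1S,4aR,8aS)-5,5,8a-trimethyl-2-oxodecahydronaphthalene-1-carboxylate F2 and (1R,2S,5R)-menthyl (1R,4aS,8aR)-5,5,8a-trimethyl-2-oxodecahydronaphthalene-1-carboxylate F3. These are separated by crystallisation or chromatography, and F2 is returned to 3 with MeOH and cat. DMAP at reflux.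

Step 5 (facial selectivity at the methyl-bearing carbon, and possible over-reduction of the twisted enoate). Fallback that delivers the methyl group, not the hydrogen, from the open convex face; it sets out from 3 and comes back at 6. NaBH4 in MeOH at 0 °C gives methyl (1S,2R,4aR,8aS)-2-hydroxy-5,5,8a-trimethyldecahydronaphthalene-1-carboxylate F4. MsCl and Et3N give methyl (1S,2R,4aR,8aS)-2-[(methylsulfonyl)oxy]-5,5,8a-trimethyldecahydronaphthalene-1-carboxylate F5, which DBU eliminates to methyl (4aR,8aS)-5,5,8a-trimethyl-3,4,4a,5,6,7,8,8a-octahydronaphthalene-1-carboxylate F6. Conjugate addition of Me2CuLi with TMSCl (THF, −78 to −20 °C), followed by NaOMe/MeOH equilibration of C1, gives 6.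

Step 10 (Elbs oxidations are low-yielding, and the product is sensitive to oxidants and to acid). Fallback that carries the third oxygen in with the arene; it sets out from 7 and comes back at 16. Commercial 2,4,5-trihydroxybenzaldehyde F7 is protected (NaH, MOMCl, DMF) as 2,4,5-tris(methoxymethoxy)benzaldehyde F8. The protocol of step 8 then gives the lithium amino alkoxide F9, the 3-lithio arene F10, after addition of 7 the dilithium adduct F11, and on work-up 3-{hydroxy[(1R,2S,4aR,8aS)-2,5,5,8a-tetramethyldecahydronaphthalen-1-yl]methyl}-2,4,5-tris(methoxymethoxy)benzaldehyde F12. The acid treatment of step 9 converts F12 directly into 16.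

Further compounds
F1 | step 2 | methyl (1R,4aS,8aR)-5,5,8a-trimethyl-2-oxodecahydronaphthalene-1-carboxylate (enantiomer of 3) | O=C1CC[C@H]2C(C)(C)CCC[C@@]2(C)[C@H]1C(=O)OC
F2 | step 2 | (1R,2S,5R)-menthyl (1S,4aR,8aS)-5,5,8a-trimethyl-2-oxodecahydronaphthalene-1-carboxylate | O=C1CC[C@@H]2C(C)(C)CCC[C@]2(C)[C@@H]1C(=O)O[C@@H]1C[C@H](C)CC[C@H]1C(C)C
F3 | step 2 | (1R,2S,5R)-menthyl (1R,4aS,8aR)-5,5,8a-trimethyl-2-oxodecahydronaphthalene-1-carboxylate | O=C1CC[C@H]2C(C)(C)CCC[C@@]2(C)[C@H]1C(=O)O[C@@H]1C[C@H](C)CC[C@H]1C(C)C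
F4 | step 5 | methyl (1S,2R,4aR,8aS)-2-hydroxy-5,5,8a-trimethyldecahydronaphthalene-1-carboxylate | O[C@@H]1CC[C@@H]2C(C)(C)CCC[C@]2(C)[C@@H]1C(=O)OC
F5 | step 5 | methyl (1S,2R,4aR,8aS)-2-[(methylsulfonyl)oxy]-5,5,8a-trimethyldecahydronaphthalene-1-carboxylate | CS(=O)(=O)O[C@@H]1CC[C@@H]2C(C)(C)CCC[C@]2(C)[C@@H]1C(=O)OC
F6 | step 5 | methyl (4aR,8aS)-5,5,8a-trimethyl-3,4,4a,5,6,7,8,8a-octahydronaphthalene-1-carboxylate | C=1CC[C@@H]2C(C)(C)CCC[C@]2(C)C=1C(=O)OC
F7 | step 10 | 2,4,5-trihydroxybenzaldehyde | O=Cc1cc(O)c(O)cc1O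
F8 | step 10 | 2,4,5-tris(methoxymethoxy)benzaldehyde | COCOc1cc(OCOC)c(C=O)cc1OCOC
F9 | step 10 | lithium α-amino alkoxide from F8 and lithium 4-methylpiperazin-1-ide | COCOc1cc(OCOC)c(C(O[Li])N2CCN(C)CC2)cc1OCOC
F10 | step 10 | 3-lithio derivative of F9 | COCOc1c([Li])c(OCOC)c(C(O[Li])N2CCN(C)CC2)cc1OCOC
F11 | step 10 | dilithium adduct of F10 and 7 | C[C@H]1CC[C@@H]2C(C)(C)CCC[C@]2(C)[C@@H]1C(O[Li])c1c(OCOC)c(OCOC)cc(C(O[Li])N2CCN(C)CC2)c1OCOC
F12 | step 10 | 3-{hydroxy[(1R,2S,4aR,8aS)-2,5,5,8a-tetramethyldecahydronaphthalen-1-yl]methyl}-2,4,5-tris(methoxymethoxy)benzaldehyde | C[C@H]1CC[C@@H]2C(C)(C)CCC[C@]2(C)[C@@H]1C(O)c1c(OCOC)c(OCOC)cc(C=O)c1OCOC
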